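**Retrosynthetic overview**
1. Target 16 ⇐ LiAlH4 opening of the cis-fused furofuranone 15: the lactone C=O becomes the CH2OH on C3 of the oxolane, the lactone oxygen becomes the benzylic OH, and both aryl pivalates are cleaved.
2. 15 ⇐ photochemical Wolff ring contraction of the 3-diazo-tetrahydropyran-4-one 13, with the ketene captured by the side-chain OH (oxane → oxolane, then lactone ring).
3. 13 ⇐ anti-aldol adduct 11 ⇐ dihydropyranone 9 + aldehyde 5 (conjugate reduction, then aldol).
4. 9 ⇐ aldehyde 5 + silyloxy diene made in the flask from 6 (asymmetric hetero-Diels–Alder); 5 ⇐ vanillin ⇐ guaiacol ⇐ catechol.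
5. Ring order: six-membered oxane (step 4) → contracted to the oxolane with the γ-lactone closed in the same step (step 7) → lactone opened (step 8).

Abbreviation: Ar = 3-methoxy-4-(pivaloyloxy)phenyl (pivaloyl = 2,2-dimethylpropanoyl). In steps 4–7 the locants are those of the pyran ring (O1, C2 carries Ar, C4 is the carbonyl); C1' is the side-chain carbinol carbon.
Target read from the SMILES as (2R,3S,4S) in the oxolane and R at the carbinol carbon.

**Step 1**
Reactants: 1 catechol (benzene-1,2-diol)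
Product: 2 guaiacol (2-methoxyphenol)
Conditions: Me2SO4 (1.0 equiv), NaOH (1.0 equiv), H2O, 40 °C; acid–base extraction, distillation
Reagents that add atoms: dimethyl sulfate, COS(=O)(=O)OC
Why: Williamson mono-O-methylation of the catecholate monoanion, which stops mainly at the monoether with one equivalent of base and alkylating agent (veratrole and catechol are removed by extraction and distillation); no stereocentre.

**Step 2**
Reactants: 2 guaiacol
Product: 4 vanillin (4-hydroxy-3-methoxybenzaldehyde), via mandelic acid 3 (not isolated)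
Conditions: OHC–CO2H (aq.), NaOH, H2O, 30 °C; then CuSO4 (cat.), air, NaOH, 95 °C; H2SO4 to pH 3
Reagents that add atoms: glyoxylic acid, O=CC(=O)O
Why: Electrophilic aromatic hydroxyalkylation of the phenoxide para to the oxygen by glyoxylate, followed by copper-catalysed aerobic oxidative decarboxylation of the mandelate to the aldehyde; no stereocentre is kept.

**Step 3**
Reactants: 4 vanillin
Product: 5 4-formyl-2-methoxyphenyl pivalate
Conditions: t-BuCOCl, Et3N, DMAP (cat.), CH2Cl2, 0 → 23 °C
Reagents that add atoms: pivaloyl chloride, CC(C)(C)C(=O)Cl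
Why: DMAP-catalysed O-acylation masks the phenol as a pivalate that survives hydride at −78 °C, amide base and light, and makes the aldehyde a better electrophile; no stereocentre.

**Step 4**
Reactants: 5 4-formyl-2-methoxyphenyl pivalate; 6 (E)-4-methoxybut-3-en-2-one
Product: 9 (2R)-2-Ar-2,3-dihydro-4H-pyran-4-one, via silyloxy diene 7 (not isolated), via silyl aldol adduct 8 (not isolated)
Conditions: 6, Me3SiOTf, Et3N, Et2O, 0 °C, volatiles removed; then 5, Ti(OiPr)4 (10 mol %), (R)-BINOL (20 mol %), Et2O, −20 → 23 °C; then CF3CO2H, CH2Cl2, 0 °C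
Reagents that add atoms: none
Why: Soft enolisation gives the Danishefsky-type diene, which undergoes a Lewis-acid-catalysed hetero-Diels–Alder reaction (Mukaiyama aldol, then acid-induced cyclisation with loss of methanol) in which the BINOL–titanium complex shields one aldehyde face and sets C2 as R (sense assigned by analogy with benzaldehyde; the antipodal ligand is used if it proves opposite).

**Step 5**
Reactants: 9 (2R)-2-Ar-2,3-dihydro-4H-pyran-4-one; 5 4-formyl-2-methoxyphenyl pivalate
Product: 11 (2R,5S)-5-[(R)-hydroxy(Ar)methyl]-2-Ar-tetrahydro-4H-pyran-4-one, via lithium enolate 10 (not isolated)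
Conditions: LiBH(s-Bu)3 (1.05 equiv), THF, −78 °C; then 5 (1.2 equiv), −78 → −20 °C; aq. NH4Cl
Reagents that add atoms: none
Why: Conjugate hydride reduction gives the C4–C5 enolate regiospecifically, and its aldol addition to 5 through a Zimmerman–Traxler chair of the ring (E)-enolate gives the anti C5/C1' relationship, while warming lets the lithium aldolate equilibrate by retro-aldol to the isomer with the side chain equatorial and trans to the C2 aryl group (C5 S, C1' R).

**Step 6**
Reactants: 11 (2R,5S)-5-[(R)-hydroxy(Ar)methyl]-2-Ar-tetrahydro-4H-pyran-4-one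
Product: 13 (2S,5S)-3-diazo-5-[(R)-hydroxy(Ar)methyl]-2-Ar-tetrahydro-4H-pyran-4-one, via trifluoroacetyl ketone 12 (not isolated)
Conditions: LiN(SiMe3)2 (2.2 equiv), THF, −78 °C; CF3CO2CH2CF3 (1.3 equiv); aq. HCl; then MeSO2N3, Et3N, H2O (1 equiv), MeCN, 23 °C
Reagents that add atoms: methanesulfonyl azide, CS(=O)(=O)N=[N+]=[N-]
Why: Kinetic deprotonation of the alkoxide–ketone at the less hindered C3 methylene, Claisen-type C-trifluoroacetylation and detrifluoroacetylative (Regitz-type) diazo transfer place the diazo group at C3 without touching C2, C5 or C1' (the C2 descriptor becomes S only through the priority change).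

**Step 7**
Reactants: 13 (2S,5S)-3-diazo-5-[(R)-hydroxy(Ar)methyl]-2-Ar-tetrahydro-4H-pyran-4-one
Product: 15 (3R,3aS,6R,6aR)-3,6-di-Ar-tetrahydro-1H,3H-furo[3,4-c]furan-1-one, via ketene 14 (not isolated)
Conditions: hν (365 nm), THF (0.01 M), 0 → 23 °C
Reagents that add atoms: none
Why: Proposed new method: photoexcitation of the s-cis-locked cyclic α-diazo ketone expels N2 with a 1,2-shift of C5 (retention) from the carbonyl carbon to C3, contracting the oxane to an oxolan-3-ylidene ketene that is captured in the flask by the neighbouring C1' hydroxyl, which can only close the cis-fused γ-lactone and so fixes C6a on protonation; the closest known reactions are the photochemical Wolff ring contraction of cyclic 2-diazo ketones and intramolecular ketene–alcohol lactonisation, which have not been shown on a 3-diazo-tetrahydropyran-4-one carrying a free hydroxyalkyl arm.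

**Step 8**
Reactants: 15 (3R,3aS,6R,6aR)-3,6-di-Ar-tetrahydro-1H,3H-furo[3,4-c]furan-1-one
Product: 16 4-[(2R,3S,4S)-4-[(R)-hydroxy(4-hydroxy-3-methoxyphenyl)methyl]-3-(hydroxymethyl)oxolan-2-yl]-2-methoxyphenol
Conditions: LiAlH4 (4 equiv), THF, 0 → 23 °C; H2O, aq. NaOH
Reagents that add atoms: none
Why: Hydride reduction of the γ-lactone to the 1,4-diol (C1 becomes the CH2OH, the lactone oxygen the benzylic OH) with concurrent reductive cleavage of both aryl pivalates; no stereocentre is touched.

**Compound list**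
1 | catechol | Oc1ccccc1O | starting material
2 | guaiacol | COc1ccccc1O | intermediate
3 | 4-hydroxy-3-methoxymandelic acid (racemic, not isolated) | COc1cc(C(O)C(=O)O)ccc1O | intermediate
4 | vanillin | COc1cc(C=O)ccc1O | intermediate
5 | 4-formyl-2-methoxyphenyl pivalate | COc1cc(C=O)ccc1OC(=O)C(C)(C)C | intermediate
6 | (E)-4-methoxybut-3-en-2-one | CO/C=C/C(C)=O | starting material
7 | (E)-1-methoxy-3-(trimethylsilyloxy)buta-1,3-diene (not isolated) | CO/C=C/C(=C)O[Si](C)(C)C | intermediate
8 | (1E,5R)-1-methoxy-5-Ar-5-(trimethylsilyloxy)pent-1-en-3-one (not isolated) | CO/C=C/C(=O)C[C@@H](O[Si](C)(C)C)c1ccc(OC(=O)C(C)(C)C)c(OC)c1 | intermediate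
9 | (2R)-2-Ar-2,3-dihydro-4H-pyran-4-one | O=C1C[C@H](c2ccc(OC(=O)C(C)(C)C)c(OC)c2)OC=C1 | intermediate
10 | lithium (2R)-2-Ar-3,6-dihydro-2H-pyran-4-olate (not isolated) | [Li]OC1=CCO[C@@H](c2ccc(OC(=O)C(C)(C)C)c(OC)c2)C1 | intermediate
11 | (2R,5S)-5-[(R)-hydroxy(Ar)methyl]-2-Ar-tetrahydro-4H-pyran-4-one | O=C1C[C@H](c2ccc(OC(=O)C(C)(C)C)c(OC)c2)OC[C@H]1[C@@H](O)c1ccc(OC(=O)C(C)(C)C)c(OC)c1 | intermediate
12 | (2R,5S)-5-[(R)-hydroxy(Ar)methyl]-2-Ar-3-(trifluoroacetyl)tetrahydro-4H-pyran-4-one (C3 unassigned, not isolated) | O=C1C(C(=O)C(F)(F)F)[C@H](c2ccc(OC(=O)C(C)(C)C)c(OC)c2)OC[C@H]1[C@@H](O)c1ccc(OC(=O)C(C)(C)C)c(OC)c1 | intermediate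
13 | (2S,5S)-3-diazo-5-[(R)-hydroxy(Ar)methyl]-2-Ar-tetrahydro-4H-pyran-4-one | O=C1C(=[N+]=[N-])[C@H](c2ccc(OC(=O)C(C)(C)C)c(OC)c2)OC[C@H]1[C@@H](O)c1ccc(OC(=O)C(C)(C)C)c(OC)c1 | intermediate
14 | {(2S,4S)-2-Ar-4-[(R)-hydroxy(Ar)methyl]oxolan-3-ylidene}methanone (ketene, not isolated) | O=C=C1[C@H](c2ccc(OC(=O)C(C)(C)C)c(OC)c2)OC[C@H]1[C@@H](O)c1ccc(OC(=O)C(C)(C)C)c(OC)c1 | intermediate
15 | (3R,3aS,6R,6aR)-3,6-di-Ar-tetrahydro-1H,3H-furo[3,4-c]furan-1-one | COc1cc([C@@H]2OC(=O)[C@H]3[C@H](c4ccc(OC(=O)C(C)(C)C)c(OC)c4)OC[C@@H]23)ccc1OC(=O)C(C)(C)C | intermediate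
16 | 4-[(2R,3S,4S)-4-[(R)-hydroxy(4-hydroxy-3-methoxyphenyl)methyl]-3-(hydroxymethyl)oxolan-2-yl]-2-methoxyphenol | COc1cc([C@H](O)[C@@H]2CO[C@@H](c3ccc(O)c(OC)c3)[C@@H]2CO)ccc1O | target

**Step count and risks**
Total steps: 8. Longest linear sequence: 8 (1 → 2 → 4 → 5 → 9 → 11 → 13 → 15 → 16).
The three steps most likely to fail are 5, 6 and 7.

The reductive aldol of step 5 is the weakest for stereocontrol. Kinetic axial attack on the enolate would put the side chain cis to the C2 aryl group, so the step relies on aldolate equilibration, and the enolate can also open by retro-oxa-Michael on warming. The fallback sets out from 9 and comes back at 11. Compound 9 is reduced with LiBH(s-Bu)3 at −78 °C and quenched to give (2R)-2-Ar-tetrahydro-4H-pyran-4-one F1. F1 is then combined with 5 under (S)-proline catalysis (DMSO, 4 °C, enamine aldol). The enamine forms at the less hindered C5, and the catalyst rather than the ring selects both faces, giving the anti (5S,1'R) adduct 11.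

The diazo transfer of step 6 runs through an alkoxide–enolate dianion, which may acylate on oxygen, enolise toward C5 or open the ring. The fallback sets out from 11 and comes back at 13. The hydroxyl is first masked (Et3SiCl, imidazole, DMF) as (2R,5S)-2-Ar-5-[(R)-Ar(triethylsilyloxy)methyl]tetrahydro-4H-pyran-4-one F2. The ordinary mono-enolate sequence (LiN(SiMe3)2, CF3CO2CH2CF3; then MeSO2N3, Et3N) then goes through the 3-trifluoroacetyl ketone F3 (not isolated) to the 3-diazo ketone silyl ether F4. Buffered fluoride (Bu4NF, AcOH, THF, 0 °C) frees the hydroxyl to give 13.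

Step 7 is the proposed new step. Carbene side paths (1,2-hydrogen shift from C2 to give a 6-aryl-dihydropyranone, O–H insertion) or slow intramolecular capture could erode it. The fallback uses known chemistry, sets out from 13 and comes back at 15. Compound 13 is photolysed in methanol so that the ketene is trapped intermolecularly, as in the standard Wolff ring contraction to an ester. This gives methyl (2R,4S)-2-Ar-4-[(R)-hydroxy(Ar)methyl]oxolane-3-carboxylate F5 as a C3 epimer mixture. DBU in toluene at 60 °C then epimerises C3 and closes the cis-fused lactone 15 with loss of methanol.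

Further compounds
F1 | step 5 | (2R)-2-Ar-tetrahydro-4H-pyran-4-one | O=C1C[C@H](c2ccc(OC(=O)C(C)(C)C)c(OC)c2)OCC1
F2 | step 6 | (2R,5S)-2-Ar-5-[(R)-Ar(triethylsilyloxy)methyl]tetrahydro-4H-pyran-4-one | O=C1C[C@H](c2ccc(OC(=O)C(C)(C)C)c(OC)c2)OC[C@H]1[C@@H](O[Si](CC)(CC)CC)c1ccc(OC(=O)C(C)(C)C)c(OC)c1
F3 | step 6 | (2R,5S)-2-Ar-5-[(R)-Ar(triethylsilyloxy)methyl]-3-(trifluoroacetyl)tetrahydro-4H-pyran-4-one (C3 unassigned) | O=C1C(C(=O)C(F)(F)F)[C@H](c2ccc(OC(=O)C(C)(C)C)c(OC)c2)OC[C@H]1[C@@H](O[Si](CC)(CC)CC)c1ccc(OC(=O)C(C)(C)C)c(OC)c1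
F4 | step 6 | (2S,5S)-3-diazo-2-Ar-5-[(R)-Ar(triethylsilyloxy)methyl]tetrahydro-4H-pyran-4-one | O=C1C(=[N+]=[N-])[C@H](c2ccc(OC(=O)C(C)(C)C)c(OC)c2)OC[C@H]1[C@@H](O[Si](CC)(CC)CC)c1ccc(OC(=O)C(C)(C)C)c(OC)c1
F5 | step 7 | methyl (2R,4S)-2-Ar-4-[(R)-hydroxy(Ar)methyl]oxolane-3-carboxylate (C3 epimers) | COC(=O)C1[C@H](c2ccc(OC(=O)C(C)(C)C)c(OC)c2)OC[C@H]1[C@@H](O)c1ccc(OC(=O)C(C)(C)C)c(OC)c1
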